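**Assumption:** the side-chain stereocentre in the SMILES is (S) (CIP order isopropenyl > ArCH2 > prenyl CH2 > H). Transient stereocentres in 17, 23, 27 and 29 form as mixtures and are erased later.

## Retrosynthetic overview

1. 31 ⇐ tetra-MOM flavonol 30 (acetal cleavage); ring C of 30 ⇐ Algar–Flynn–Oyamada oxidative cyclisation of 2'-hydroxychalcone 28.
2. 28 ⇐ intermolecular Claisen–Schmidt aldol condensation of ring A acetophenone 24 (carrying the side chain) with ring B aldehyde 26; this makes the C2–C3 bond of the chromone.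
3. 24 ⇐ phenol 20 by ortho-specific formylation, MeMgBr addition and oxidation; the single free phenol fixes which oxygen becomes O1 (8- and not 6-substitution).
4. 20 ⇐ Evans alkylation of 3-arylpropanoyl imide 9 with prenyl bromide (sets the S centre), then acyl → isopropenyl (Weinreb amide, MeMgBr, Cp2TiMe2).
5. 9 ⇐ 2,4,6-trihydroxybenzaldehyde 1 (MOM/TIPS differentiation, Wittig, hydrogenation). Rings A and B are bought; ring C is the only ring formed, and it is formed last.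

## Route

Step 1
Reactants: 1 2,4,6-trihydroxybenzaldehyde
Product: 2 2-hydroxy-4,6-bis(methoxymethoxy)benzaldehyde
Conditions: MOMCl (2.2 equiv), iPr2NEt, CH2Cl2, 0 °C → rt
Reagents that add atoms: chloromethyl methyl ether, COCCl
Why: Williamson-type O-alkylation in which the hydroxyl hydrogen-bonded to the formyl group is the least nucleophilic and stays free.

Step 2
Reactants: 2 2-hydroxy-4,6-bis(methoxymethoxy)benzaldehyde
Product: 3 2,4-bis(methoxymethoxy)-6-{[tri(propan-2-yl)silyl]oxy}benzaldehyde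
Conditions: TIPSCl, imidazole, DMF, 40 °C
Reagents that add atoms: chlorotri(propan-2-yl)silane, CC(C)[Si](Cl)(C(C)C)C(C)C
Why: Silylation gives a fluoride-labile ether orthogonal to MOM that marks the oxygen destined to become O1 and survives the basic and organometallic steps that follow.

Step 3
Reactants: 3 2,4-bis(methoxymethoxy)-6-{[tri(propan-2-yl)silyl]oxy}benzaldehyde; 4 benzyl (triphenyl-λ5-phosphanylidene)acetate
Product: 5 benzyl (2E)-3-[2,4-bis(methoxymethoxy)-6-{[tri(propan-2-yl)silyl]oxy}phenyl]prop-2-enoate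
Conditions: toluene, 110 °C
Reagents that add atoms: none
Why: Wittig olefination with a stabilised ylide is E-selective and needs no base, so the aryl silyl ether is untouched.

Step 4
Reactants: 5 benzyl (2E)-3-[2,4-bis(methoxymethoxy)-6-{[tri(propan-2-yl)silyl]oxy}phenyl]prop-2-enoate
Product: 6 3-[2,4-bis(methoxymethoxy)-6-{[tri(propan-2-yl)silyl]oxy}phenyl]propanoic acid
Conditions: H2 (1 atm), 10% Pd/C, EtOAc, rt
Reagents that add atoms: none
Why: Catalytic hydrogenation saturates the cinnamate C=C and hydrogenolyses the benzyl ester in one operation, with no hydroxide that could attack the silyl ether.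

Step 5
Reactants: 6 3-[2,4-bis(methoxymethoxy)-6-{[tri(propan-2-yl)silyl]oxy}phenyl]propanoic acid; 7 (4S)-4-benzyl-1,3-oxazolidin-2-one
Product: 9 (4S)-4-benzyl-3-{3-[2,4-bis(methoxymethoxy)-6-{[tri(propan-2-yl)silyl]oxy}phenyl]propanoyl}-1,3-oxazolidin-2-one, via mixed pivalic anhydride 8 (not isolated)
Conditions: PivCl, Et3N, THF, −20 °C; then 7, LiCl, −20 °C → rt
Reagents that add atoms: pivaloyl chloride, CC(C)(C)C(=O)Cl (its acyl group is held only in intermediate 8)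
Why: Mixed-anhydride N-acylation, in which the hindered pivaloyl carbonyl directs the LiCl-activated oxazolidinone to the desired acyl carbon.

Step 6
Reactants: 9 (4S)-4-benzyl-3-{3-[2,4-bis(methoxymethoxy)-6-{[tri(propan-2-yl)silyl]oxy}phenyl]propanoyl}-1,3-oxazolidin-2-one; 10 1-bromo-3-methylbut-2-ene (prenyl bromide)
Product: 12 (4S)-4-benzyl-3-[(2S)-2-{[2,4-bis(methoxymethoxy)-6-{[tri(propan-2-yl)silyl]oxy}phenyl]methyl}-5-methylhex-4-enoyl]-1,3-oxazolidin-2-one, via sodium Z-enolate 11 (not isolated)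
Conditions: NaN(SiMe3)2, THF, −78 °C; then 10, −78 → −40 °C
Reagents that add atoms: sodium bis(trimethylsilyl)amide, C[Si](C)(C)[N-][Si](C)(C)C.[Na+] (sodium is held only in intermediate 11)
Why: Evans asymmetric alkylation, in which the chelated Z-enolate is shielded on one face by the C4 benzyl group and prenyl bromide adds to the other face to set the (2S) centre (dr ≥ 95:5 expected; minor isomer removed by chromatography).

Step 7
Reactants: 12 (4S)-4-benzyl-3-[(2S)-2-{[2,4-bis(methoxymethoxy)-6-{[tri(propan-2-yl)silyl]oxy}phenyl]methyl}-5-methylhex-4-enoyl]-1,3-oxazolidin-2-one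
Product: 14 (2S)-2-{[2,4-bis(methoxymethoxy)-6-{[tri(propan-2-yl)silyl]oxy}phenyl]methyl}-5-methylhex-4-enoic acid, via lithium peroxycarboxylate 13 (not isolated)
Conditions: LiOH, 30% H2O2, THF/H2O, 0 °C; then Na2SO3; 1 M HCl to pH 4 at 0 °C
Reagents that add atoms: hydrogen peroxide, OO; lithium hydroxide, [Li+].[OH-] (lithium is held only in intermediate 13)
Why: Hydroperoxide cleavage of the imide attacks the exocyclic carbonyl selectively and does not epimerise the α-centre or epoxidise the isolated alkene.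

Step 8
Reactants: 14 (2S)-2-{[2,4-bis(methoxymethoxy)-6-{[tri(propan-2-yl)silyl]oxy}phenyl]methyl}-5-methylhex-4-enoic acid
Product: 16 (2S)-2-{[2,4-bis(methoxymethoxy)-6-{[tri(propan-2-yl)silyl]oxy}phenyl]methyl}-N-methoxy-N,5-dimethylhex-4-enamide, via acyl imidazole 15 (not isolated)
Conditions: 1,1'-carbonyldiimidazole, CH2Cl2, rt; then MeNHOMe·HCl, rt
Reagents that add atoms: 1,1'-carbonyldiimidazole, O=C(n1ccnc1)n1ccnc1 (imidazolyl is held only in intermediate 15); N,O-dimethylhydroxylamine hydrochloride, CNOC.Cl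
Why: Weinreb amide formation through an acyl imidazole is a mild, base-free amidation that leaves the α-centre intact.

Step 9
Reactants: 16 (2S)-2-{[2,4-bis(methoxymethoxy)-6-{[tri(propan-2-yl)silyl]oxy}phenyl]methyl}-N-methoxy-N,5-dimethylhex-4-enamide
Product: 18 (3S)-3-{[2,4-bis(methoxymethoxy)-6-{[tri(propan-2-yl)silyl]oxy}phenyl]methyl}-6-methylhept-5-en-2-one, via magnesium chelate 17 (not isolated)
Conditions: MeMgBr, THF, 0 °C; cold aq NH4Cl
Reagents that add atoms: methylmagnesium bromide, C[Mg]Br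
Why: Weinreb ketone synthesis, in which the stable five-membered magnesium chelate prevents over-addition and releases the ketone only on cold quench, so the α-centre is not enolised.

Step 10
Reactants: 18 (3S)-3-{[2,4-bis(methoxymethoxy)-6-{[tri(propan-2-yl)silyl]oxy}phenyl]methyl}-6-methylhept-5-en-2-one
Product: 19 {3,5-bis(methoxymethoxy)-2-[(2S)-5-methyl-2-(prop-1-en-2-yl)hex-4-en-1-yl]phenoxy}tri(propan-2-yl)silane
Conditions: Cp2TiMe2 (3 equiv), toluene/THF, 65 °C, dark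
Reagents that add atoms: dimethyltitanocene Cp2TiMe2, C[Ti](C)(C1C=CC=C1)C1C=CC=C1
Why: Petasis methylenation uses a non-basic titanium methylidene, so the epimerisable α-centre is carried unchanged into the isopropenyl (lavandulyl) unit.

Step 11
Reactants: 19 {3,5-bis(methoxymethoxy)-2-[(2S)-5-methyl-2-(prop-1-en-2-yl)hex-4-en-1-yl]phenoxy}tri(propan-2-yl)silane
Product: 20 3,5-bis(methoxymethoxy)-2-[(2S)-5-methyl-2-(prop-1-en-2-yl)hex-4-en-1-yl]phenol
Conditions: Bu4NF, THF, 0 °C; aq NH4Cl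
Reagents that add atoms: none
Why: Fluoride desilylation frees only the one phenol flanked by the side chain and leaves the MOM acetals and alkenes alone.

Step 12
Reactants: 20 3,5-bis(methoxymethoxy)-2-[(2S)-5-methyl-2-(prop-1-en-2-yl)hex-4-en-1-yl]phenol
Product: 22 2-hydroxy-4,6-bis(methoxymethoxy)-3-[(2S)-5-methyl-2-(prop-1-en-2-yl)hex-4-en-1-yl]benzaldehyde, via hydroxymethylphenol 21 (not isolated)
Conditions: MgCl2, Et3N, (CH2O)n, THF, reflux; aq NH4Cl
Reagents that add atoms: paraformaldehyde (formaldehyde), C=O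
Why: Casnati–Skattebøl ortho-formylation, in which the magnesium phenoxide delivers formaldehyde only to the single free ortho position and a second formaldehyde oxidises the hydroxymethyl group by hydride transfer.

Step 13
Reactants: 22 2-hydroxy-4,6-bis(methoxymethoxy)-3-[(2S)-5-methyl-2-(prop-1-en-2-yl)hex-4-en-1-yl]benzaldehyde
Product: 23 2-(1-hydroxyethyl)-3,5-bis(methoxymethoxy)-6-[(2S)-5-methyl-2-(prop-1-en-2-yl)hex-4-en-1-yl]phenol (about 1:1 at the carbinol carbon)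
Conditions: MeMgBr (3 equiv), THF, −20 → 0 °C; aq NH4Cl, used crude
Reagents that add atoms: methylmagnesium bromide, C[Mg]Br
Why: Grignard addition to the aldehyde after deprotonation of the phenol, with the new carbinol centre left uncontrolled because it is oxidised in the next step.

Step 14
Reactants: 23 2-(1-hydroxyethyl)-3,5-bis(methoxymethoxy)-6-[(2S)-5-methyl-2-(prop-1-en-2-yl)hex-4-en-1-yl]phenol
Product: 24 1-{2-hydroxy-4,6-bis(methoxymethoxy)-3-[(2S)-5-methyl-2-(prop-1-en-2-yl)hex-4-en-1-yl]phenyl}ethan-1-one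
Conditions: MnO2 (15 equiv), CH2Cl2, rt
Reagents that add atoms: none
Why: Neutral MnO2 oxidation of the activated benzylic alcohol gives the hydrogen-bonded ortho-hydroxyacetophenone without touching the alkenes or the phenol.

Step 15
Reactants: 25 2,4-dihydroxybenzaldehyde
Product: 26 2,4-bis(methoxymethoxy)benzaldehyde
Conditions: NaH, MOMCl, DMF, 0 °C → rt
Reagents that add atoms: chloromethyl methyl ether, COCCl
Why: Williamson etherification of both phenoxides (NaH also overcomes the chelated ortho hydroxyl) gives base-stable acetals for the condensation.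

Step 16
Reactants: 24 1-{2-hydroxy-4,6-bis(methoxymethoxy)-3-[(2S)-5-methyl-2-(prop-1-en-2-yl)hex-4-en-1-yl]phenyl}ethan-1-one; 26 2,4-bis(methoxymethoxy)benzaldehyde
Product: 28 (2E)-3-[2,4-bis(methoxymethoxy)phenyl]-1-{2-hydroxy-4,6-bis(methoxymethoxy)-3-[(2S)-5-methyl-2-(prop-1-en-2-yl)hex-4-en-1-yl]phenyl}prop-2-en-1-one, via β-hydroxy ketone 27 (not isolated)
Conditions: KOH, EtOH/H2O, rt, 36 h
Reagents that add atoms: none
Why: Claisen–Schmidt crossed aldol condensation between the only enolisable ketone and a non-enolisable aldehyde, followed by E1cB dehydration to the E-enone.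

Step 17
Reactants: 28 (2E)-3-[2,4-bis(methoxymethoxy)phenyl]-1-{2-hydroxy-4,6-bis(methoxymethoxy)-3-[(2S)-5-methyl-2-(prop-1-en-2-yl)hex-4-en-1-yl]phenyl}prop-2-en-1-one
Product: 30 2-[2,4-bis(methoxymethoxy)phenyl]-3-hydroxy-5,7-bis(methoxymethoxy)-8-[(2S)-5-methyl-2-(prop-1-en-2-yl)hex-4-en-1-yl]-4H-chromen-4-one, via dihydroflavonol 29 (not isolated)
Conditions: 30% H2O2, 2 M NaOH, MeOH/THF, 0 °C → rt
Reagents that add atoms: hydrogen peroxide, OO
Why: Algar–Flynn–Oyamada reaction, in which the 2'-phenoxide closes ring C and hydroperoxide oxidises C3 and then dehydrogenates the 3-hydroxyflavanone, while alkaline H2O2 does not epoxidise the isolated alkenes.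

Step 18
Reactants: 30 2-[2,4-bis(methoxymethoxy)phenyl]-3-hydroxy-5,7-bis(methoxymethoxy)-8-[(2S)-5-methyl-2-(prop-1-en-2-yl)hex-4-en-1-yl]-4H-chromen-4-one
Product: 31 2-(2,4-dihydroxyphenyl)-3,5,7-trihydroxy-8-[(2S)-5-methyl-2-(prop-1-en-2-yl)hex-4-en-1-yl]-4H-chromen-4-one
Conditions: 3 M aq HCl/MeOH (1:5), 45 °C, monitored and stopped at full conversion
Reagents that add atoms: none
Why: Acid-catalysed transacetalisation removes all four aryl MOM groups, and the side-chain stereocentre is a non-acidic allylic C–H that brief, mild acid does not disturb.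

## Compound list

1 | 2,4,6-trihydroxybenzaldehyde | O=Cc1c(O)cc(O)cc1O | starting material
2 | 2-hydroxy-4,6-bis(methoxymethoxy)benzaldehyde | O=Cc1c(O)cc(OCOC)cc1OCOC | intermediate
3 | 2,4-bis(methoxymethoxy)-6-{[tri(propan-2-yl)silyl]oxy}benzaldehyde | O=Cc1c(O[Si](C(C)C)(C(C)C)C(C)C)cc(OCOC)cc1OCOC | intermediate
4 | benzyl (triphenyl-λ5-phosphanylidene)acetate | O=C(OCc1ccccc1)C=P(c1ccccc1)(c1ccccc1)c1ccccc1 | starting material
5 | benzyl (2E)-3-[2,4-bis(methoxymethoxy)-6-{[tri(propan-2-yl)silyl]oxy}phenyl]prop-2-enoate | O=C(OCc1ccccc1)/C=C/c1c(O[Si](C(C)C)(C(C)C)C(C)C)cc(OCOC)cc1OCOC | intermediate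
6 | 3-[2,4-bis(methoxymethoxy)-6-{[tri(propan-2-yl)silyl]oxy}phenyl]propanoic acid | OC(=O)CCc1c(O[Si](C(C)C)(C(C)C)C(C)C)cc(OCOC)cc1OCOC | intermediate
7 | (4S)-4-benzyl-1,3-oxazolidin-2-one | O=C1N[C@@H](Cc2ccccc2)CO1 | starting material
8 | mixed anhydride of 6 with pivalic acid (not isolated) | CC(C)(C)C(=O)OC(=O)CCc1c(O[Si](C(C)C)(C(C)C)C(C)C)cc(OCOC)cc1OCOC | intermediate
9 | (4S)-4-benzyl-3-{3-[2,4-bis(methoxymethoxy)-6-{[tri(propan-2-yl)silyl]oxy}phenyl]propanoyl}-1,3-oxazolidin-2-one | O=C(CCc1c(O[Si](C(C)C)(C(C)C)C(C)C)cc(OCOC)cc1OCOC)N1[C@@H](Cc2ccccc2)COC1=O | intermediate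
10 | 1-bromo-3-methylbut-2-ene (prenyl bromide) | CC(C)=CCBr | starting material
11 | sodium Z-enolate of imide 9 (not isolated) | [Na+].[O-]/C(=C\Cc1c(O[Si](C(C)C)(C(C)C)C(C)C)cc(OCOC)cc1OCOC)N1[C@@H](Cc2ccccc2)COC1=O | intermediate
12 | (4S)-4-benzyl-3-[(2S)-2-{[2,4-bis(methoxymethoxy)-6-{[tri(propan-2-yl)silyl]oxy}phenyl]methyl}-5-methylhex-4-enoyl]-1,3-oxazolidin-2-one | O=C([C@@H](CC=C(C)C)Cc1c(O[Si](C(C)C)(C(C)C)C(C)C)cc(OCOC)cc1OCOC)N1[C@@H](Cc2ccccc2)COC1=O | intermediate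
13 | lithium (2S)-2-{[2,4-bis(methoxymethoxy)-6-{[tri(propan-2-yl)silyl]oxy}phenyl]methyl}-5-methylhex-4-eneperoxoate (not isolated) | [Li+].[O-]OC(=O)[C@@H](CC=C(C)C)Cc1c(O[Si](C(C)C)(C(C)C)C(C)C)cc(OCOC)cc1OCOC | intermediate
14 | (2S)-2-{[2,4-bis(methoxymethoxy)-6-{[tri(propan-2-yl)silyl]oxy}phenyl]methyl}-5-methylhex-4-enoic acid | OC(=O)[C@@H](CC=C(C)C)Cc1c(O[Si](C(C)C)(C(C)C)C(C)C)cc(OCOC)cc1OCOC | intermediate
15 | (2S)-2-{[2,4-bis(methoxymethoxy)-6-{[tri(propan-2-yl)silyl]oxy}phenyl]methyl}-1-(1H-imidazol-1-yl)-5-methylhex-4-en-1-one (not isolated) | O=C([C@@H](CC=C(C)C)Cc1c(O[Si](C(C)C)(C(C)C)C(C)C)cc(OCOC)cc1OCOC)n1ccnc1 | intermediate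
16 | (2S)-2-{[2,4-bis(methoxymethoxy)-6-{[tri(propan-2-yl)silyl]oxy}phenyl]methyl}-N-methoxy-N,5-dimethylhex-4-enamide | CON(C)C(=O)[C@@H](CC=C(C)C)Cc1c(O[Si](C(C)C)(C(C)C)C(C)C)cc(OCOC)cc1OCOC | intermediate
17 | bromomagnesium alkoxide (tetrahedral chelate) from MeMgBr addition to amide 16 (not isolated) | CON(C)C(C)(O[Mg]Br)[C@@H](CC=C(C)C)Cc1c(O[Si](C(C)C)(C(C)C)C(C)C)cc(OCOC)cc1OCOC | intermediate
18 | (3S)-3-{[2,4-bis(methoxymethoxy)-6-{[tri(propan-2-yl)silyl]oxy}phenyl]methyl}-6-methylhept-5-en-2-one | CC(=O)[C@@H](CC=C(C)C)Cc1c(O[Si](C(C)C)(C(C)C)C(C)C)cc(OCOC)cc1OCOC | intermediate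
19 | {3,5-bis(methoxymethoxy)-2-[(2S)-5-methyl-2-(prop-1-en-2-yl)hex-4-en-1-yl]phenoxy}tri(propan-2-yl)silane | C=C(C)[C@@H](CC=C(C)C)Cc1c(O[Si](C(C)C)(C(C)C)C(C)C)cc(OCOC)cc1OCOC | intermediate
20 | 3,5-bis(methoxymethoxy)-2-[(2S)-5-methyl-2-(prop-1-en-2-yl)hex-4-en-1-yl]phenol | C=C(C)[C@@H](CC=C(C)C)Cc1c(O)cc(OCOC)cc1OCOC | intermediate
21 | 2-(hydroxymethyl)-3,5-bis(methoxymethoxy)-6-[(2S)-5-methyl-2-(prop-1-en-2-yl)hex-4-en-1-yl]phenol (as magnesium salt, not isolated) | C=C(C)[C@@H](CC=C(C)C)Cc1c(O)c(CO)c(OCOC)cc1OCOC | intermediate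
22 | 2-hydroxy-4,6-bis(methoxymethoxy)-3-[(2S)-5-methyl-2-(prop-1-en-2-yl)hex-4-en-1-yl]benzaldehyde | C=C(C)[C@@H](CC=C(C)C)Cc1c(O)c(C=O)c(OCOC)cc1OCOC | intermediate
23 | 2-(1-hydroxyethyl)-3,5-bis(methoxymethoxy)-6-[(2S)-5-methyl-2-(prop-1-en-2-yl)hex-4-en-1-yl]phenol (carbinol epimers) | C=C(C)[C@@H](CC=C(C)C)Cc1c(O)c(C(C)O)c(OCOC)cc1OCOC | intermediate
24 | 1-{2-hydroxy-4,6-bis(methoxymethoxy)-3-[(2S)-5-methyl-2-(prop-1-en-2-yl)hex-4-en-1-yl]phenyl}ethan-1-one | C=C(C)[C@@H](CC=C(C)C)Cc1c(O)c(C(C)=O)c(OCOC)cc1OCOC | intermediate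
25 | 2,4-dihydroxybenzaldehyde | O=Cc1ccc(O)cc1O | starting material
26 | 2,4-bis(methoxymethoxy)benzaldehyde | O=Cc1ccc(OCOC)cc1OCOC | intermediate
27 | 3-[2,4-bis(methoxymethoxy)phenyl]-3-hydroxy-1-{2-hydroxy-4,6-bis(methoxymethoxy)-3-[(2S)-5-methyl-2-(prop-1-en-2-yl)hex-4-en-1-yl]phenyl}propan-1-one (carbinol epimers, not isolated) | C=C(C)[C@@H](CC=C(C)C)Cc1c(O)c(C(=O)CC(O)c2ccc(OCOC)cc2OCOC)c(OCOC)cc1OCOC | intermediate
28 | (2E)-3-[2,4-bis(methoxymethoxy)phenyl]-1-{2-hydroxy-4,6-bis(methoxymethoxy)-3-[(2S)-5-methyl-2-(prop-1-en-2-yl)hex-4-en-1-yl]phenyl}prop-2-en-1-one | C=C(C)[C@@H](CC=C(C)C)Cc1c(O)c(C(=O)/C=C/c2ccc(OCOC)cc2OCOC)c(OCOC)cc1OCOC | intermediate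
29 | 2-[2,4-bis(methoxymethoxy)phenyl]-3-hydroxy-5,7-bis(methoxymethoxy)-8-[(2S)-5-methyl-2-(prop-1-en-2-yl)hex-4-en-1-yl]-2,3-dihydro-4H-chromen-4-one (C2/C3 mixture, not isolated) | C=C(C)[C@@H](CC=C(C)C)Cc1c(OCOC)cc(OCOC)c2c1OC(c1ccc(OCOC)cc1OCOC)C(O)C2=O | intermediate
30 | 2-[2,4-bis(methoxymethoxy)phenyl]-3-hydroxy-5,7-bis(methoxymethoxy)-8-[(2S)-5-methyl-2-(prop-1-en-2-yl)hex-4-en-1-yl]-4H-chromen-4-one | C=C(C)[C@@H](CC=C(C)C)Cc1c(OCOC)cc(OCOC)c2c(=O)c(O)c(-c3ccc(OCOC)cc3OCOC)oc12 | intermediate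
31 | 2-(2,4-dihydroxyphenyl)-3,5,7-trihydroxy-8-[(2S)-5-methyl-2-(prop-1-en-2-yl)hex-4-en-1-yl]-4H-chromen-4-one | C=C(C)[C@@H](CC=C(C)C)Cc1c(O)cc(O)c2c(=O)c(O)c(-c3ccc(O)cc3O)oc12 | target

## Step count and risks

Total steps: 18. Longest linear sequence: 17 (steps 1–14, then 16–18); step 15 is a one-step branch.

**Step 17 (Algar–Flynn–Oyamada).** Chalcones with a 6'-alkoxy group can divert to aurones by attack of the phenoxide at the α-carbon. The fallback sets out from 22 and 26 and comes back at 30. Aldehyde 26 is homologated with dimethyl (1-diazo-2-oxopropyl)phosphonate, K2CO3 and MeOH to 1-ethynyl-2,4-bis(methoxymethoxy)benzene F1. Its lithium acetylide (n-BuLi, THF, −78 °C, 2.2 equiv) adds to 22 to give the propargylic alcohol F2, and MnO2 oxidises this to the ynone F3. Et2NH in EtOH followed by warming closes ring C by 6-endo oxa-Michael addition through the enaminone, giving the flavone F4. LiN(iPr)2 at −78 °C lithiates C3, B(OMe)3 traps the anion as the boronate F5, and NaOH/H2O2 at 0 °C oxidises the C–B bond to give 30. No phenoxide meets an epoxide on this path, and none of the reagents attacks the isolated alkenes.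

**Step 18 (global MOM removal).** Protic acid can add the 7-hydroxyl or solvent across the isopropenyl or prenyl alkene. The fallback sets out from 30 and comes back at 31. Instead of protic hydrolysis, 30 is treated with Me3SiOSO2CF3 and 2,2'-bipyridyl in CH2Cl2 at 0 °C → rt. This exchanges the four aryl methoxymethyl groups for silyl groups under buffered, aprotic conditions (the 3-hydroxyl is silylated as well) and gives the pentakis(trimethylsilyl) ether F6. Water in THF at neutral pH then hydrolyses the aryl silyl ethers to 31.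

**Step 14 (oxidation of the free ortho-hydroxybenzylic alcohol).** The electron-rich carbinol 23 can ionise to an ortho-quinone methide and oligomerise before or during oxidation. The fallback sets out from 22 and comes back at 24. The phenol of 22 is capped first (allyl bromide, K2CO3, DMF) to give the allyl ether F7. MeMgBr then gives the carbinol F8, which cannot form a quinone methide, and Dess–Martin periodinane gives the ketone F9. Pd(PPh3)4 with morpholine (zerovalent palladium, π-allyl transfer to the amine) removes the allyl group and gives 24 without affecting the MOM ethers or the unactivated alkenes.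

## Further compounds

F1 | step 17 | 1-ethynyl-2,4-bis(methoxymethoxy)benzene | C#Cc1ccc(OCOC)cc1OCOC
F2 | step 17 | 2-{3-[2,4-bis(methoxymethoxy)phenyl]-1-hydroxyprop-2-yn-1-yl}-3,5-bis(methoxymethoxy)-6-[(2S)-5-methyl-2-(prop-1-en-2-yl)hex-4-en-1-yl]phenol | C=C(C)[C@@H](CC=C(C)C)Cc1c(O)c(C(O)C#Cc2ccc(OCOC)cc2OCOC)c(OCOC)cc1OCOC
F3 | step 17 | 3-[2,4-bis(methoxymethoxy)phenyl]-1-{2-hydroxy-4,6-bis(methoxymethoxy)-3-[(2S)-5-methyl-2-(prop-1-en-2-yl)hex-4-en-1-yl]phenyl}prop-2-yn-1-one | C=C(C)[C@@H](CC=C(C)C)Cc1c(O)c(C(=O)C#Cc2ccc(OCOC)cc2OCOC)c(OCOC)cc1OCOC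
F4 | step 17 | 2-[2,4-bis(methoxymethoxy)phenyl]-5,7-bis(methoxymethoxy)-8-[(2S)-5-methyl-2-(prop-1-en-2-yl)hex-4-en-1-yl]-4H-chromen-4-one | C=C(C)[C@@H](CC=C(C)C)Cc1c(OCOC)cc(OCOC)c2c(=O)cc(-c3ccc(OCOC)cc3OCOC)oc12
F5 | step 17 | dimethyl {2-[2,4-bis(methoxymethoxy)phenyl]-5,7-bis(methoxymethoxy)-8-[(2S)-5-methyl-2-(prop-1-en-2-yl)hex-4-en-1-yl]-4-oxo-4H-chromen-3-yl}boronate | C=C(C)[C@@H](CC=C(C)C)Cc1c(OCOC)cc(OCOC)c2c(=O)c(B(OC)OC)c(-c3ccc(OCOC)cc3OCOC)oc12
F6 | step 18 | 2-{2,4-bis[(trimethylsilyl)oxy]phenyl}-3,5,7-tris[(trimethylsilyl)oxy]-8-[(2S)-5-methyl-2-(prop-1-en-2-yl)hex-4-en-1-yl]-4H-chromen-4-one | C=C(C)[C@@H](CC=C(C)C)Cc1c(O[Si](C)(C)C)cc(O[Si](C)(C)C)c2c(=O)c(O[Si](C)(C)C)c(-c3ccc(O[Si](C)(C)C)cc3O[Si](C)(C)C)oc12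
F7 | step 14 | 4,6-bis(methoxymethoxy)-3-[(2S)-5-methyl-2-(prop-1-en-2-yl)hex-4-en-1-yl]-2-(prop-2-en-1-yloxy)benzaldehyde | C=C(C)[C@@H](CC=C(C)C)Cc1c(OCC=C)c(C=O)c(OCOC)cc1OCOC
F8 | step 14 | 1-{4,6-bis(methoxymethoxy)-3-[(2S)-5-methyl-2-(prop-1-en-2-yl)hex-4-en-1-yl]-2-(prop-2-en-1-yloxy)phenyl}ethan-1-ol | C=C(C)[C@@H](CC=C(C)C)Cc1c(OCC=C)c(C(C)O)c(OCOC)cc1OCOC
F9 | step 14 | 1-{4,6-bis(methoxymethoxy)-3-[(2S)-5-methyl-2-(prop-1-en-2-yl)hex-4-en-1-yl]-2-(prop-2-en-1-yloxy)phenyl}ethan-1-one | C=C(C)[C@@H](CC=C(C)C)Cc1c(OCC=C)c(C(C)=O)c(OCOC)cc1OCOC
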